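## Structural features

The target 14 is a dihydroflavonol. Benzene ring A is fused to a six-membered oxygen heterocycle, ring C (O1, C2, C3, C4, C4a, C8a), which carries the catechol ring B on C2, a hydroxyl on C3 and a ketone on C4 conjugated with ring A. The C7 oxygen of ring A, para to C4 and meta to O1, is etherified with a geranyl chain that holds two isolated trisubstituted alkenes, the inner one E. C2 and C3 are adjacent stereocentres, both R, with ring B and the C3 hydroxyl trans to each other. The α-ketol is base-sensitive, because enolisation towards C3 allows β-elimination of the O1 phenoxide, which opens ring C and scrambles both centres. The geranyl aryl ether excludes hydrogenolysis and strong acid, its alkenes compete for any electrophilic oxidant, and the free catechol is easily oxidised. The carbon skeleton is small, so the real difficulty is to place oxygen on C3 and C4 in the right relative and absolute sense next to C2 while the side chain is left alone. The key step exploits the fact that C3 and C4 can be the two carbons of a cis alkene inside ring C, conjugated with ring A, in a 2-aryl-2H-chromene; the C7 oxygen para to C4 then makes the C4–O bond of the resulting oxirane the one that opens.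

## Logic of the disconnections

From 14 to 13. The two O–H bonds of the ring B catechol are traced back to O–Si bonds. A free catechol would not survive hypochlorite, copper or gold, whereas a silyl ether can be removed at the very end without base (which opens ring C of the ketol), without strong acid and without hydrogen (both of which attack the geranyl ether). The gain is that every earlier intermediate is neutral, non-chelating and chromatographable. The forward step needs a fluoride source buffered on the acidic side.

From 13 to 11. The C4=O bond is traced back to the C4–O bond of an oxirane bridging C3 and C4; the C3–O bond of 13 is the oxirane bond that stays. This turns the α-ketol into a single functional group whose two C–O bonds are made together, and it puts the change of oxidation level on C4, the carbon that the C7 oxygen activates. The forward step must open the oxirane at C4 only, bring in an oxygen that becomes a carbonyl in the same flask, suppress the 1,2-hydride shift from C3, and leave the C3–O bond untouched so that C3 inherits its configuration.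

From 11 to 10 (the key disconnection). Both oxirane bonds, C3–O and C4–O, are cut, leaving the cis C3=C4 alkene of 10. Two of the three stereocentres vanish and only C2 remains. The alkene is conjugated with ring A and cis by ring constraint, which is the substrate class on which manganese–salen oxygen transfer is most selective. The forward step must attack the face opposite the C2 aryl group, ignore the two side-chain alkenes, and run in a medium in which the acid-labile product survives. The structures of 10 and 11 are consistent with each other and with 14: C2 is S in 10 and R in 11, 13 and 14 with no change of geometry, because C3 outranks the aryl carbon once it bears oxygen.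

From 10 to 9. The C4–C4a vinyl–aryl bond is cut, which opens ring C. C3 and C4 become a terminal alkyne and ring A becomes a 1,3-dioxygenated benzene with a free position para to the geranyloxy group. An alkyne is at the right oxidation level for the ring alkene, and the closure does not involve the C2–O1 bond or its stereocentre. The forward step must close 6-endo, must choose the position para to the geranyloxy group over the one between the two oxygens, and must not ionise the benzylic C2–O1 bond.

From 9 to 8 and 3. The C2–O1 ether bond is cut, which divides the molecule into two halves of similar size: ring A with the side chain (3) and ring B with a propargylic three-carbon unit (8). A propargylic C–O bond next to a terminal alkyne can be formed enantioselectively through a copper allenylidene, so 8 may be racemic. The forward step must alkylate an electron-rich phenol on oxygen and not on carbon, and must set with high selectivity the one stereocentre from which the other two are later derived.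

From 8 to 5 and 6. The C2–C3 bond between the carbinol carbon and the alkyne is cut, together with the acyl–oxygen bond of the carbonate. Acetylide addition to an aromatic aldehyde needs no stereocontrol, and the alkoxide can be acylated in the same flask, which saves a step. The forward step only has to avoid a nucleophilic leaving group, hence the tert-butyl carbonate.

From 5 to 4, and from 3 to 1 and 2. Two O–Si bonds in 5 and the O–CH2 bond between the ring A oxygen and the side chain in 3 are cut. This arrives at four commercial compounds. The forward steps must mono-alkylate a symmetrical diphenol on oxygen and keep the E alkene of the chain.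

## Other disconnections considered

Alternative 1: The cut removes ring A altogether. C4a–C8a, C5–C6 and C7–C8 are broken, so that C8a and C8 come from an ynol ether on the C2 oxygen, C4a and C5 from an ynone at C4, and C6 and C7 from tert-butoxyethyne A3. In the forward step a cationic monovalent rhodium catalyst ([Rh(cod)2]BF4 with a bisphosphine) would join the tethered diyne A2 and A3 through a rhodacyclopentadiene, alkyne insertion and reductive elimination, to give the flavanone A1 with rings A and C formed together.
- In its favour: three C–C bonds and two rings form in one operation, and C2 and C3 are built in an open chain before any ring exists. No oxidant ever meets the geranyl chain; on this point the alternative is better than the chosen plan, whose step 6 depends on chemoselectivity.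
- Against it here: A2 combines an ynol ether of a secondary benzylic alcohol, hard to make and easily hydrated, with a terminal ynone. The α-carbon of that ynone (C3) is a stereocentre and its β-carbon (C2) carries a leaving group, so epimerisation and β-elimination threaten before the key step. The orientation of A3 (tert-butoxy on C7 and not C6) rests only on electronic matching in the metallacycle.
- After the key step, A1 still needs tert-butyl ether cleavage beside three silyl ethers, geranylation of the C7 phenol and a triple desilylation.
- Comparison: structurally it builds a benzene ring that can be bought, where the chosen plan builds only ring C. Mechanistically both are catalytic and both fix the absolute configuration before the key step, so they are equal there. In step count it is clearly longer than eight.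

Alternative 2: The cut is the O1–C8a aryl ether bond, which unfolds ring C into the anti-configured open-chain β-hydroxy ketone A5 with a fluorine ortho to the acyl group on ring A. In the forward step the potassium alkoxide at C2 adds to the fluorine-bearing carbon, the Meisenheimer complex loses fluoride, and the flavanone A4 forms. C2 keeps its configuration because its C–O bond is not touched.
- In its favour: the fluoroarene fixes the substitution of ring A, which is better than step 5 of the chosen plan, where two ortho positions compete. Both stereocentres come from one acyclic anti-aldol, and again no oxidation is run beside the geranyl chain, also a point on which it is better.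
- Against it here: the nucleophile is the alkoxide of an aldol, so retro-aldol cleavage and enolate epimerisation at C3 compete under the base the closure needs. The fluoride is activated by a single acyl group whose acceptor strength is lowered by the para geranyloxy donor. An anti-selective glycolate aldol leading to A5 would need an auxiliary and extra functional-group changes. The 4-methoxybenzyl ether must later be removed oxidatively beside the electron-rich side chain.
- Comparison: the number of stereocentres to control is equal, and A4 is about as far from 14 as 11 is, so the end games are equal. The ionic, strongly basic ring closure is the weaker mechanism for a ketol, and making A5 should take more steps than the five that lead to 10.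

Alternative 3: The cut takes C3 out of ring C. The C2–C3 and C3–C4 bonds are broken, leaving the 3-siloxy-2-arylbenzofuran A7, whose furan carbons become C2 and C4 of the flavanone. In the forward step a zinc carbenoid bearing a 4-methoxybenzyloxy group would cyclopropanate the enol ether double bond of A7, and protonolysis of the internal bond of the siloxycyclopropane would give the flavanone A6.
- In its favour: A7 is one silylation away from an easily assembled benzofuranone, and ring A is regiochemically fixed. If the step worked, the route could match or undercut eight steps, so on step economy it is potentially the equal or the better.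
- Against it here: the double bond is part of an aromatic furan, so cyclopropanation costs that stabilisation, and α-alkoxy zinc carbenoids are not established reagents. C3 would be set in the carbenoid addition and C2 in the protonolysis, neither under a chiral controlling element, so a racemate is the best to be expected and the trans relationship would rest on later equilibration.
- Comparison: mechanistically it would be new chemistry on this substrate class, whereas every step of the chosen plan is a known reaction type. Structurally it forms both stereocentres last and under the least control, while the chosen plan sets C2 by asymmetric catalysis and relays it to C3.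

Key step: step 6

Assumption: the sense of induction of the copper–pybox catalyst in step 4 is taken to be such that the (R,R)-ligand gives the (S)-ether; if the first analysis shows the opposite, the mirror-image ligand is used with no other change.

## Route

Step 1
Reactants: 1 resorcinol; 2 geranyl bromide
Product: 3 3-geranyloxyphenol (3-{[(2E)-3,7-dimethylocta-2,6-dien-1-yl]oxy}phenol)
Conditions: 1 (3 equiv), K2CO3 (1.1 equiv), acetone, reflux
Reagents that add atoms: none
Why: Williamson ether synthesis; the mono-phenoxide of 1 alkylates on oxygen by SN2 at the primary allylic carbon, so the E alkene is untouched, and the excess of water-soluble 1 suppresses the bis-ether and is washed out.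

Step 2
Reactants: 4 3,4-dihydroxybenzaldehyde
Product: 5 3,4-bis(tert-butyldimethylsilyloxy)benzaldehyde
Conditions: TBSCl (2.4 equiv), imidazole (5 equiv), DMF, 0 °C → rt
Reagents that add atoms: tert-butyldimethylsilyl chloride, CC(C)(C)[Si](C)(C)Cl
Why: Imidazole-promoted silylation of both phenols; the silyl ethers mask the catechol against hypochlorite, copper and gold and are the only groups that can later be removed without base, strong acid or hydrogen.

Step 3
Reactants: 5 3,4-bis(tert-butyldimethylsilyloxy)benzaldehyde; 6 ethynylmagnesium bromide
Product: 8 rac-tert-butyl 1-[3,4-bis(tert-butyldimethylsilyloxy)phenyl]prop-2-yn-1-yl carbonate, via bromomagnesium propargylic alkoxide 7 (not isolated)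
Conditions: 6 (1.1 equiv), THF, −78 → 0 °C; then Boc2O (1.3 equiv), 0 °C → rt; aq. NH4Cl
Reagents that add atoms: di-tert-butyl dicarbonate, CC(C)(C)OC(=O)OC(=O)OC(C)(C)C
Why: Grignard 1,2-addition of the acetylide forms the C2–C3 bond and a racemic carbinol, whose magnesium alkoxide is acylated in the same flask by Boc2O. The racemate is acceptable because step 4 is enantioconvergent, and the tert-butyl carbonate is chosen because it later leaves as CO2 and poorly nucleophilic tert-butoxide.

Step 4
Reactants: 8 rac-tert-butyl 1-[3,4-bis(tert-butyldimethylsilyloxy)phenyl]prop-2-yn-1-yl carbonate; 3 3-geranyloxyphenol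
Product: 9 (S)-1-[3,4-bis(tert-butyldimethylsilyloxy)phenyl]prop-2-yn-1-yl 3-geranyloxyphenyl ether
Conditions: 3 (1.5 equiv), CuOTf·½C6H6 (5 mol%), (R,R)-Ph-pybox (10 mol%), iPr2NEt (1.2 equiv), CH2Cl2, −20 °C
Reagents that add atoms: none
Why: Copper-catalysed enantioselective propargylic etherification: the copper acetylide of 8 expels the carbonate to give a planar copper allenylidene, which erases the stereocentre of 8, and the phenol oxygen of 3 adds to the γ-carbon on the face left open by the pybox ligand, setting the future C2 as S. An aprotic solvent keeps competing oxygen nucleophiles out.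

Step 5
Reactants: 9 (S)-1-[3,4-bis(tert-butyldimethylsilyloxy)phenyl]prop-2-yn-1-yl 3-geranyloxyphenyl ether
Product: 10 (2S)-7-geranyloxy-2-[3,4-bis(tert-butyldimethylsilyloxy)phenyl]-2H-chromene
Conditions: Ph3PAuNTf2 (2 mol%), 2,6-di-tert-butyl-4-methylpyridine (5 mol%), CH2Cl2, 0 °C → rt, dark
Reagents that add atoms: none
Why: Gold-catalysed intramolecular alkyne hydroarylation (6-endo-dig Friedel–Crafts-type attack on the gold-activated alkyne, then protodeauration) forms C4–C4a; the ring position para to the geranyloxy group is the more activated and less hindered of the two ortho positions and should give the 7-substituted chromene. The C2–O1 bond is never broken, so the S configuration is carried over, and the hindered pyridine buffers traces of acid that could ionise the benzylic ether.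

Step 6
Reactants: 10 (2S)-7-geranyloxy-2-[3,4-bis(tert-butyldimethylsilyloxy)phenyl]-2H-chromene
Product: 11 (2R,3S,4S)-3,4-epoxy-7-geranyloxy-3',4'-bis(tert-butyldimethylsilyloxy)flavan (2,3-trans; oxirane oxygen on the face opposite ring B)
Conditions: (S,S)-(salen)MnCl [salen = N,N'-bis(3,5-di-tert-butylsalicylidene)-1,2-cyclohexanediaminate] (5 mol%), 4-phenylpyridine N-oxide (20 mol%), aq. NaOCl (Na2HPO4 buffer, pH 11.3), CH2Cl2, 0 °C; cold work-up, filtration through basic alumina, used crude
Reagents that add atoms: sodium hypochlorite, [Na+].[O-]Cl
Why: NaOCl oxidises the trivalent manganese complex to a pentavalent oxomanganese species, to which the cis C3=C4 alkene of 10 approaches side-on; the closest known reaction type is the Jacobsen–Katsuki epoxidation of 2H-chromenes. Oxygen is transferred stepwise: the C3–O bond forms first and leaves a C4 radical stabilised by ring A, which then collapses onto the manganese-bound oxygen to form the C4–O bond. The three-membered ring is thus closed by radical collapse, and it must be cis-fused because the six-membered ring forbids rotation about C3–C4. C3 and C4 are set together by the choice of alkene face: the C2 aryl group shields its own face, and the (S,S)-catalyst, which delivers the (3S,4S)-oxirane to simple 2H-chromenes, prefers the same open face, so substrate and catalyst are matched. Any minor enantiomer of 10 is mismatched, reacts more slowly and to a diastereomer, so the step should also raise the stereochemical purity. The step needs chemoselectivity for the conjugated cis alkene over the two isolated trisubstituted alkenes of the geranyl chain; the catalyst's intrinsic preference for conjugated cis alkenes secures this, and hypochlorite at pH 11.3 carries neither a peracid nor free hypochlorous acid. The basic buffered medium also protects the para-alkoxybenzylic oxirane, which is why it is not chromatographed on silica. C2 is not touched.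

Step 7
Reactants: 11 (2R,3S,4S)-3,4-epoxy-7-geranyloxy-3',4'-bis(tert-butyldimethylsilyloxy)flavan
Product: 13 (2R,3R)-7-geranyloxy-3-hydroxy-3',4'-bis(tert-butyldimethylsilyloxy)flavanone, via C4 alkoxysulfonium camphorsulfonate 12 (not isolated)
Conditions: DMSO (10 equiv), CH2Cl2, (±)-camphor-10-sulfonic acid (1.1 equiv, added last), −20 °C; then Et3N (4 equiv), −20 °C → rt; pH 7 buffer
Reagents that add atoms: dimethyl sulfoxide, CS(C)=O
Why: Kornblum-type oxidative opening of an epoxide by DMSO with a Swern-like collapse: protonation opens the oxirane at C4 only, because that cation is benzylic and stabilised by the C7 oxygen para to it, and DMSO captures it as alkoxysulfonium ion 12. Et3N then forms the sulfur ylide, which removes H4 intramolecularly and releases Me2S and the C4 ketone. The C3–O bond is never broken, so C3 keeps its geometry and becomes 3R only through the change in priorities.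

Step 8
Reactants: 13 (2R,3R)-7-geranyloxy-3-hydroxy-3',4'-bis(tert-butyldimethylsilyloxy)flavanone
Product: 14 (2R,3R)-2-(3,4-dihydroxyphenyl)-7-geranyloxy-3-hydroxy-2,3-dihydro-4H-chromen-4-one (CNP0508026.1)
Conditions: Et3N·3HF (6 equiv), THF, 0 °C → rt, under argon; pH 7 buffer work-up
Reagents that add atoms: none
Why: Fluoride-mediated cleavage of the two aryl silyl ethers, driven by Si–F bond formation; the amine–HF complex is slightly acidic, so neither the base-sensitive ketol nor the acid-sensitive geranyl ether is endangered, and C2 and C3 are not touched.

## Compound list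

1 | resorcinol | Oc1cccc(O)c1 | starting material
2 | geranyl bromide | CC(C)=CCC/C(C)=C/CBr | starting material
3 | 3-geranyloxyphenol | CC(C)=CCC/C(C)=C/COc1cccc(O)c1 | intermediate
4 | 3,4-dihydroxybenzaldehyde | O=Cc1ccc(O)c(O)c1 | starting material
5 | 3,4-bis(tert-butyldimethylsilyloxy)benzaldehyde | O=Cc1ccc(O[Si](C)(C)C(C)(C)C)c(O[Si](C)(C)C(C)(C)C)c1 | intermediate
6 | ethynylmagnesium bromide | C#C[Mg]Br | starting material
7 | bromomagnesium 1-[3,4-bis(tert-butyldimethylsilyloxy)phenyl]prop-2-yn-1-olate (racemic) | C#CC(O[Mg]Br)c1ccc(O[Si](C)(C)C(C)(C)C)c(O[Si](C)(C)C(C)(C)C)c1 | intermediate (not isolated)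
8 | rac-tert-butyl 1-[3,4-bis(tert-butyldimethylsilyloxy)phenyl]prop-2-yn-1-yl carbonate | C#CC(OC(=O)OC(C)(C)C)c1ccc(O[Si](C)(C)C(C)(C)C)c(O[Si](C)(C)C(C)(C)C)c1 | intermediate
9 | (S)-1-[3,4-bis(tert-butyldimethylsilyloxy)phenyl]prop-2-yn-1-yl 3-geranyloxyphenyl ether | CC(C)=CCC/C(C)=C/COc1cccc(O[C@H](c2ccc(O[Si](C)(C)C(C)(C)C)c(O[Si](C)(C)C(C)(C)C)c2)C#C)c1 | intermediate
10 | (2S)-7-geranyloxy-2-[3,4-bis(tert-butyldimethylsilyloxy)phenyl]-2H-chromene | CC(C)=CCC/C(C)=C/COc1ccc2c(c1)O[C@H](c1ccc(O[Si](C)(C)C(C)(C)C)c(O[Si](C)(C)C(C)(C)C)c1)C=C2 | intermediate
11 | (2R,3S,4S)-3,4-epoxy-7-geranyloxy-3',4'-bis(tert-butyldimethylsilyloxy)flavan (2,3-trans) | CC(C)=CCC/C(C)=C/COc1ccc2c(c1)O[C@H](c1ccc(O[Si](C)(C)C(C)(C)C)c(O[Si](C)(C)C(C)(C)C)c1)[C@H]3O[C@@H]23 | intermediate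
12 | [2,3-trans-7-geranyloxy-3-hydroxy-3',4'-bis(tert-butyldimethylsilyloxy)flavan-4-yl]oxydimethylsulfonium camphor-10-sulfonate (C2 and C3 as in 13, C4 epimers) | CC(C)=CCC/C(C)=C/COc1ccc2c(c1)O[C@H](c1ccc(O[Si](C)(C)C(C)(C)C)c(O[Si](C)(C)C(C)(C)C)c1)[C@@H](O)C2O[S+](C)C.CC1(C)C2CCC1(CS(=O)(=O)[O-])C(=O)C2 | intermediate (not isolated)
13 | (2R,3R)-7-geranyloxy-3-hydroxy-3',4'-bis(tert-butyldimethylsilyloxy)flavanone | CC(C)=CCC/C(C)=C/COc1ccc2c(c1)O[C@H](c1ccc(O[Si](C)(C)C(C)(C)C)c(O[Si](C)(C)C(C)(C)C)c1)[C@@H](O)C2=O | intermediate
14 | (2R,3R)-2-(3,4-dihydroxyphenyl)-7-geranyloxy-3-hydroxy-2,3-dihydro-4H-chromen-4-one | CC(C)=CCC/C(C)=C/COc1ccc2c(c1)O[C@H](c1ccc(O)c(O)c1)[C@@H](O)C2=O | target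

## Step count and least certain steps

Total: 8 steps. Longest linear sequence: 7 steps (4 → 5 → 8 → 9 → 10 → 11 → 13 → 14).

Step 6 (key step). Most likely to go wrong are solvolytic opening of the oxirane at C4 during reaction or work-up, competing oxidation of the side-chain alkenes or of the doubly activated C2–H bond, and incomplete facial selectivity if aryl shielding and catalyst preference reinforce each other less than expected.
Fallback, from 10 to 13 without an oxirane: hydroboration of 10 with 9-BBN (THF, 0 °C → rt) should place boron on C3, β to ring A and anti to the C2 aryl group, and should spare the trisubstituted side-chain alkenes; this gives the 2,3-trans C3-borane F1. Oxidation with NaBO3·4H2O gives the (2R,3S)-flavan-3-ol F2. DDQ in wet CH2Cl2 then abstracts hydride from C4, which the C7 oxygen activates, and water captures the cation to give the 2,3-trans-flavan-3,4-diol F3. A second equivalent of DDQ oxidises the benzylic carbinol of F3 to the ketone, returning to the route at 13. Facial control here rests on the substrate alone.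

Step 4. Most likely to go wrong are attack of the allenylidene by a ring carbon of the electron-rich phenol instead of its oxygen, and loss of enantioselectivity through uncatalysed ionisation of the electron-rich benzylic carbonate.
Fallback, from 5 and 6 to 9: the addition of step 3 is worked up with aqueous NH4Cl to give the racemic 1-[3,4-bis(tert-butyldimethylsilyloxy)phenyl]prop-2-yn-1-ol F4. Kinetic resolution with immobilised Candida antarctica lipase B and vinyl acetate should acylate the enantiomer with the large aryl and small ethynyl group in the usual arrangement, giving the (R)-acetate F5, which is separated from the slow-reacting half of F4. Ethanolysis of F5 with the same lipase gives the (R)-alcohol F6. A Mitsunobu reaction of F6 with 3 (PPh3, diisopropyl azodicarboxylate, toluene, 0 °C) forms the ether with inversion and returns to the route at 9; oxygen alkylation is then guaranteed by the mechanism.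

Step 5. Most likely to go wrong are cyclisation at the ring position between the two oxygens, ionisation of the benzylic C2–O1 bond under the cationic gold catalyst with loss of configuration at C2, and light-induced ring opening of the chromene.
Fallback, from 2 to 10 with ring A regiochemistry fixed from the start:
- Commercial 7-hydroxychromone is alkylated with 2 (K2CO3, acetone) to give 7-geranyloxychromone F6a, listed below as F7.
- Commercial 4-bromocatechol is silylated (TBSCl, imidazole) to 4-bromo-1,2-bis(tert-butyldimethylsilyloxy)benzene F8 and converted (n-BuLi, B(OiPr)3, −78 °C, mild aqueous work-up) into [3,4-bis(tert-butyldimethylsilyloxy)phenyl]boronic acid F9.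
- Enantioselective conjugate addition of F9 to the chromone F7 (Pd(OCOCF3)2, chiral tert-butyl pyridine–oxazoline ligand of the antipode that gives the 2S product, NH4PF6, H2O, ClCH2CH2Cl, 60 °C) gives the (2S)-flavanone F10.
- NaBH4 reduction gives the (2S,4S)-flavan-4-ol F11, and non-acidic dehydration with Burgess reagent returns to the route at 10.

Step 7. Most likely to go wrong are a 1,2-hydride shift from C3 to the C4 cation (Meinwald-type rearrangement to the 3-ketone), ionisation of the alkoxysulfonium ion before the base step, and acid damage to the geranyl ether.
Fallback, from 11 to 13 in two separate events: methanolysis of 11 (MeOH, pyridinium p-toluenesulfonate, 0 °C) opens the oxirane at C4 to the 2,3-trans-4-methoxyflavan-3-ol F12. DDQ in CH2Cl2 with pH 7 buffer then abstracts hydride from C4 of F12, and hydrolysis of the oxocarbenium ion releases methanol and the ketone, returning to the route at 13.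

## Further compounds

F1 | step 6 | 2,3-trans-3-(9-borabicyclo[3.3.1]nonan-9-yl)-7-geranyloxy-3',4'-bis(tert-butyldimethylsilyloxy)flavan | CC(C)=CCC/C(C)=C/COc1ccc2c(c1)O[C@H](c1ccc(O[Si](C)(C)C(C)(C)C)c(O[Si](C)(C)C(C)(C)C)c1)[C@@H](B1C3CCCC1CCC3)C2
F2 | step 6 | (2R,3S)-7-geranyloxy-3',4'-bis(tert-butyldimethylsilyloxy)flavan-3-ol | CC(C)=CCC/C(C)=C/COc1ccc2c(c1)O[C@H](c1ccc(O[Si](C)(C)C(C)(C)C)c(O[Si](C)(C)C(C)(C)C)c1)[C@@H](O)C2
F3 | step 6 | 2,3-trans-7-geranyloxy-3',4'-bis(tert-butyldimethylsilyloxy)flavan-3,4-diol (C4 epimers) | CC(C)=CCC/C(C)=C/COc1ccc2c(c1)O[C@H](c1ccc(O[Si](C)(C)C(C)(C)C)c(O[Si](C)(C)C(C)(C)C)c1)[C@@H](O)C2O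
F4 | step 4 | rac-1-[3,4-bis(tert-butyldimethylsilyloxy)phenyl]prop-2-yn-1-ol | C#CC(O)c1ccc(O[Si](C)(C)C(C)(C)C)c(O[Si](C)(C)C(C)(C)C)c1
F5 | step 4 | (R)-1-[3,4-bis(tert-butyldimethylsilyloxy)phenyl]prop-2-yn-1-yl acetate | C#C[C@@H](OC(C)=O)c1ccc(O[Si](C)(C)C(C)(C)C)c(O[Si](C)(C)C(C)(C)C)c1
F6 | step 4 | (R)-1-[3,4-bis(tert-butyldimethylsilyloxy)phenyl]prop-2-yn-1-ol | C#C[C@@H](O)c1ccc(O[Si](C)(C)C(C)(C)C)c(O[Si](C)(C)C(C)(C)C)c1
F7 | step 5 | 7-geranyloxychromone | CC(C)=CCC/C(C)=C/COc1ccc2c(c1)occc2=O
F8 | step 5 | 4-bromo-1,2-bis(tert-butyldimethylsilyloxy)benzene | Brc1ccc(O[Si](C)(C)C(C)(C)C)c(O[Si](C)(C)C(C)(C)C)c1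
F9 | step 5 | [3,4-bis(tert-butyldimethylsilyloxy)phenyl]boronic acid | OB(O)c1ccc(O[Si](C)(C)C(C)(C)C)c(O[Si](C)(C)C(C)(C)C)c1
F10 | step 5 | (2S)-7-geranyloxy-3',4'-bis(tert-butyldimethylsilyloxy)flavanone | CC(C)=CCC/C(C)=C/COc1ccc2c(c1)O[C@H](c1ccc(O[Si](C)(C)C(C)(C)C)c(O[Si](C)(C)C(C)(C)C)c1)CC2=O
F11 | step 5 | (2S,4S)-7-geranyloxy-3',4'-bis(tert-butyldimethylsilyloxy)flavan-4-ol | CC(C)=CCC/C(C)=C/COc1ccc2c(c1)O[C@H](c1ccc(O[Si](C)(C)C(C)(C)C)c(O[Si](C)(C)C(C)(C)C)c1)C[C@@H]2O
F12 | step 7 | 2,3-trans-7-geranyloxy-4-methoxy-3',4'-bis(tert-butyldimethylsilyloxy)flavan-3-ol (C4 epimers) | CC(C)=CCC/C(C)=C/COc1ccc2c(c1)O[C@H](c1ccc(O[Si](C)(C)C(C)(C)C)c(O[Si](C)(C)C(C)(C)C)c1)[C@@H](O)C2OC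
A1 | alternative 1 | (2R,3R)-7-tert-butoxy-3,3',4'-tris(tert-butyldimethylsilyloxy)flavanone | CC(C)(C)Oc1ccc2c(c1)O[C@H](c1ccc(O[Si](C)(C)C(C)(C)C)c(O[Si](C)(C)C(C)(C)C)c1)[C@@H](O[Si](C)(C)C(C)(C)C)C2=O
A2 | alternative 1 | 1-[3,4-bis(tert-butyldimethylsilyloxy)phenyl]-1-ethynyloxy-2-(tert-butyldimethylsilyloxy)pent-4-yn-3-one (configured as in A1) | C#CO[C@H](c1ccc(O[Si](C)(C)C(C)(C)C)c(O[Si](C)(C)C(C)(C)C)c1)[C@@H](O[Si](C)(C)C(C)(C)C)C(=O)C#C
A3 | alternative 1 | tert-butoxyethyne | C#COC(C)(C)C
A4 | alternative 2 | (2R,3R)-7-geranyloxy-3-(4-methoxybenzyloxy)-3',4'-bis(triisopropylsilyloxy)flavanone | CC(C)=CCC/C(C)=C/COc1ccc2c(c1)O[C@H](c1ccc(O[Si](C(C)C)(C(C)C)C(C)C)c(O[Si](C(C)C)(C(C)C)C(C)C)c1)[C@@H](OCc1ccc(OC)cc1)C2=O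
A5 | alternative 2 | anti-1-(2-fluoro-4-geranyloxyphenyl)-3-hydroxy-2-(4-methoxybenzyloxy)-3-[3,4-bis(triisopropylsilyloxy)phenyl]propan-1-one (configured as in A4) | CC(C)=CCC/C(C)=C/COc1ccc(c(F)c1)C(=O)[C@H](OCc1ccc(OC)cc1)[C@H](O)c1ccc(O[Si](C(C)C)(C(C)C)C(C)C)c(O[Si](C(C)C)(C(C)C)C(C)C)c1
A6 | alternative 3 | (2R,3R)-7-geranyloxy-3-(4-methoxybenzyloxy)-3',4'-bis(tert-butyldimethylsilyloxy)flavanone | CC(C)=CCC/C(C)=C/COc1ccc2c(c1)O[C@H](c1ccc(O[Si](C)(C)C(C)(C)C)c(O[Si](C)(C)C(C)(C)C)c1)[C@@H](OCc1ccc(OC)cc1)C2=O
A7 | alternative 3 | 6-geranyloxy-2-[3,4-bis(tert-butyldimethylsilyloxy)phenyl]-3-(tert-butyldimethylsilyloxy)benzofuran | CC(C)=CCC/C(C)=C/COc1ccc2c(c1)oc(-c1ccc(O[Si](C)(C)C(C)(C)C)c(O[Si](C)(C)C(C)(C)C)c1)c2O[Si](C)(C)C(C)(C)C
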